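An easy step first: at a steady ligand level, a complex exchanging a ligand behaves like a first-order lag with one lifetime (pseudo-first-order). Here the starting complex passes through the complex with one exchanged to the complex with two exchanged, so two lags stand in series, with lifetimes τa and τb.

| setting | summer | dusk | blue | amber | grey |
|---|---|---|---|---|---|
| starting complex | 0.067 M | 0.20 M | 0.10 M | 0.10 M | 0.10 M |
| incoming ligand | 2.5 equiv | 2.5 equiv | 2.50 equiv | 4.00 equiv | 1.50 equiv |
| remark | run made earlier | run made earlier |  |  |  |
| time |  |  | 15 min | 15 min | 15 min |
- summer (time / min: complex with two exchanged / %): 1.00: 1.2; 3.00: 2.8; 6.00: 7.0; 10.0: 15.7
- dusk (time / min: complex with two exchanged / %): 1.00: 4.9; 3.00: 18.2; 6.00: 32.4; 10.0: 47.5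

(readings scatter by 1 percentage point)
- which of these holds the largest part of the starting complex at the end of blue (complex with two exchanged / complex with one exchanged / starting complex)
- which of these holds the largest part of the starting complex at the end of amber (complex with two exchanged / complex with one exchanged / starting complex)
- which of these holds the largest part of the starting complex at the end of grey (complex with two exchanged / complex with one exchanged / starting complex)
- amount of complex with two exchanged at the end of grey, in percent of the starting complex charged


Early on, a reading y of the complex with two exchanged at time t gives the pair time, τp = √(τa·τb), which stays the same if the two lags swap places: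

τp = t/√(2y) = 3.19 min (first dusk reading)

So these readings give the size of the pair, not its order. Yet a puzzle appears: 10.0 min is 3.13 pair times, where an equal-lifetime chain gives 82.0%, and dusk reads 47.5%.

The ligand level clears up part of this. Each complex with two exchanged took two ligands, so dusk keeps 62.0% of its charge before the complex with one exchanged is counted. That cuts the count and the chain's yield:

count = 1.94, chain = 57.8%

Lifetimes scale inversely with ligand concentration, so for grey we reckon:

τp = 10.6 min, count = 1.41, chain at the charged level = 41.1%

That figure holds the ligand at its charge and is not our estimate of grey. The forecast commits further, from “two consecutive bimolecular steps” with rate constants of 0.9 for the first and 0.3 for the second, per molar per minute: complex with one exchanged for blue, complex with two exchanged for amber, complex with one exchanged for grey, and 16% (11% to 21%).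

The flasks end with starting complex in blue (46.6%), complex with two exchanged in amber (57.7%) and starting complex in grey (63.2%), and grey gives 17.7%.

    complex with one exchanged + incoming ligand → leaving ligand + complex with two exchanged (k = 0.0200 M⁻¹ s⁻¹)
    complex with two exchanged → over-reaction product (k = 2.50 × 10⁻⁶ s⁻¹)
    incoming ligand ⇌ dormant form (K = 0.800, k = 0.00220 s⁻¹)
    starting complex + incoming ligand → leaving ligand + complex with one exchanged (k = 0.00670 M⁻¹ s⁻¹)

Grey's half-lives as charged, 11 min for the first step and 3.9 min for the second, make a pair time of 9.60 min, with the longer one first, the reverse of the forecast's order. Part of grey's shortfall against 41.1% comes from ligand passing to the dormant form, together with the length of the run: without that step, grey reaches 28.6% instead of 17.7%, and left for 150 min it reaches 63.1%. In the neighbour charged with 6.00 equiv, the same reckoning gives a pair time as charged of 2.40 min, so 15 min counts 6.25 pair times, and the complex with two exchanged holds 77.8%.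

(The runs were computed from invented constants; the scatter is artificial.)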